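## Analysis of the target

Numbering: carbocycle C1–C10; the oxolane oxygen bridges C1 and C4; C10 is the methyl carbinol; C8 carries the acyloxy group; C5=C6 is the enol-lactone alkene; C7=C11 is the butenolide alkene; C12 is the lactone carbonyl; C13 is the acetoxymethyl carbon; C14 and C15 are the methyls on C10 and C4.

The target is a ten-membered carbocycle crossed by a 1,4-ether bridge (a cis-2,2,5-trisubstituted oxolane) and fused at C6–C7 to a γ-ylidenebutenolide (O–C6(=C5)–C7=C11–C12=O). It has four ring stereocentres, C1 (S), C4 (R, quaternary), C8 (S) and C10 (R, tertiary carbinol), and a fifth in the (S)-2-methyloxirane-2-carboxylate on O8. C1 and C4 are cis across the oxolane, C1 and C10 are vicinal oxygenated carbons, and the C8 and C10 oxygens are 1,3-syn along the chain C7–C8–C9–C10–C1. Sensitive groups are the glycidic ester (acid, halide, nucleophiles), the primary allylic acetate (base, low-valent metals), the cross-conjugated enol lactone (base, hydration) and the free C10 hydroxyl, which can add across the ring to C6. The difficulty is the medium ring, which has to be closed at a fully substituted alkene carbon while the (Z) relationship of C6 and C12 on C7=C11 is kept. The strategy rests on one feature: C6 and C12 are 1,4-related carbonyl carbons, so the ring bond C6–C7 joins an acyl carbon to the β-carbon of an enoate. Both are acceptor sites, so no polar step joins them directly, but a reductive nickel cycle can couple them as two electrophiles. A (Z)-γ-keto acid then closes by itself to the butenolide.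

## Retrosynthetic reasoning

**O8 acyl bond.** The target 36 is cut at the ester into diol 31 and (S)-epoxy acid 34. The epoxide tolerates neither fluoride, iodide nor low-valent nickel, so it goes on last. Only the secondary C8 hydroxyl of 31 can be acylated under mild conditions, since the C10 hydroxyl is tertiary. Acid 34 comes from 2-methylprop-2-en-1-ol 32 by Sharpless epoxidation (33) and oxidation.

**Enol lactone and acetate.** Ylidenebutenolide 30 (precursor of 31) is the dehydrated ring tautomer of a (Z)-γ-keto acid. Cutting C6–O and hydrating C5=C6 leads to keto ester 27, in which the C6 ketone is cis to the C12 silylethyl ester. Forward, fluoride frees the acid and the primary C13 hydroxyl; acetylation then esterifies C13 and drives loss of the lactol oxygen (28, 29). The C5=C6 geometry is set by the ring, which accepts only the cis arrangement of C4 and C7.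

**C6–C7, the ring bond.** Keto enoate 27 is cut between the ketone carbon and the alkene into seco compound 26, which has an S-2-pyridyl thioester at C6 and a (Z)-vinyl iodide at C7. This is the only ring bond whose two ends can each be made as a stable electrophile by standard chemistry. Cutting here also removes the ten-membered ring and the 1,4-dicarbonyl dissonance in one operation. The forward reaction must keep the alkene geometry and beat dimerisation.

**Thioester.** The acyl donor of 26 is made last, from acid 25, because it would not survive acetylides or Lewis acids. C6 therefore travels as a primary triethylsilyl ether (23), which is oxidised directly to aldehyde 24 and then to 25.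

**Iodoenoate.** The tetrasubstituted alkene of 23 is cut at C7–I and C11–C13, giving ynoate 20. Forward, iodide adds to C7 and the resulting allenolate 21 takes up a one-carbon carbonyl electrophile at C11. The electrophile enters anti to iodine, as in the hydroiodination of alkynoates, which puts iodine cis to the ester (22).

**C7–C8 and the C8 stereocentre.** Ynoate 20 is cut into aldehyde 12 and silylethyl propiolate 15 (from 13 and 14). The C10 centre is quaternary and gives little 1,3-induction, so C8 is set by reagent control: addition (17), oxidation to ynone 18 and asymmetric transfer hydrogenation to 19.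

**C8–C9 and the C5–C6 arm.** Aldehyde 12 is the ozonolysis product of the allyl carbinol 10. Its C8–C9 bond comes from opening the terminal epoxide of 8 with a vinyl nucleophile (9). The C6 oxygen comes from hydroboration of the vinyl group of 6, and epoxide 6 from the 1,2-diol 4.

**Oxolane, C1 and C10.** Diol 4 is cut at O–C1 to epoxy alcohol 3, whose tertiary hydroxyl opens the epoxide 5-exo with inversion at C1. Epoxide 3 comes from Sharpless epoxidation of allylic alcohol 2, and 2 from allylic oxidation of (R)-linalool 1. Linalool supplies C4 with its methyl and the two-carbon arm; one catalyst-controlled step sets C1 and C10.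

## Alternatives that were turned down

**Alternative 1: radical closure of the oxolane through C3–C4.** The oxolane is cut at C3–C4. A primary C3 radical, generated from bromide A1 by a tin hydride chain, adds 5-exo to the β-carbon of a β-alkoxycrotonate and gives oxolane ester A2.
- For: it builds the quaternary C4 and delivers the C5–C6 arm already at the carboxyl level. The chosen route needs a hydroboration and two oxidations for that (steps 4, 15, 16), so on this point the alternative is stronger.
- Against: C4 is created by face selection on a trisubstituted alkene whose two exocyclic groups (methyl and the ester arm) differ little, and the β-methyl upsets the conformational preference that makes simple β-alkoxyacrylates cis-selective. A1 needs C1 and C10 set beforehand in separate steps. Stoichiometric tin is required.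
- Comparison: it only replaces the first four steps of the chosen route and leaves the ring problem untouched. The chosen route takes C4 from the chiral pool and reaches the cis-oxolane in two steps.

**Alternative 2: oxidative cyclisation of a diol onto the C4=C5 alkene.** The oxolane is cut at O–C4. The C1,C10-diol of (E)-alkene A3 is engaged by an octavalent osmium catalyst with an amine N-oxide and acid, and adds syn across C4=C5 to give the cis-oxolane A4.
- For: the closure is stereospecific and has no regiochemical ambiguity. The epoxide opening used here could in principle leak to the six-membered ether, so on this point the alternative is as strong or stronger. Free hydroxyls are tolerated.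
- Against: A4 carries a hydroxyl on C5, which in the target is a vinylic CH. With C6 at the acyl level needed for the chosen ring closure, this oxygen cannot serve as the leaving group for C5=C6 and would have to be removed in extra steps. A3 also needs a separate asymmetric dihydroxylation.
- Comparison: longer, and again silent on the ten-membered ring. The chosen route makes the same oxolane without a surplus oxygen.

**Alternative 3: Ramberg–Bäcklund ring contraction.** The C5=C6 alkene is cut. The eleven-membered cyclic sulfone A5 (sulfur between C5 and C6) is halogenated at C6 in situ by a dihalodifluoromethane with hydroxide on alumina, closes to the episulfone, loses sulfur dioxide and gives the ylidenebutenolide A6.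
- For: it closes a larger ring through a soft sulfur nucleophile and then forms C5=C6 at the final oxidation level. No separate dehydration is needed and every step type is known; both points are stronger than in the chosen route.
- Against: the strongly basic medium meets a butenolide whose extended enolate can expel the C13 or C8 silyloxy groups. The α-oxygenated sulfone at C6 is itself prone to ionise. Making A5 requires a C6–S bond at the lactone γ-position and the C6–C7 bond by other means, so the assembly is longer.
- Comparison: the chosen strategy offers a neutral, reductive ring closure from a linear precursor whose two ends come from standard chemistry, and it makes C6–C7 and the ring in one step.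

Key step: step 18

Remark: the tertiary C10 hydroxyl is carried as a triethylsilyl ether from step 6 to step 20. This keeps it from retro-aldol cleavage next to the C8 carbonyl intermediates and from adding across the ring to C6.

Remark: the sense of induction in the two Sharpless epoxidations and in the transfer hydrogenation is taken from the established empirical models.

## Route

Step 1
Reactants: 1 (R)-linalool
Product: 2 (2E,6R)-2,6-dimethylocta-2,7-diene-1,6-diol
Conditions: SeO2 (cat.), t-BuOOH, salicylic acid (cat.), CH2Cl2, rt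
Reagents that add atoms: selenium dioxide, O=[Se]=O; tert-butyl hydroperoxide, CC(C)(C)OO
Why: Catalytic SeO2 allylic oxidation (ene reaction, then [2,3]-shift) attacks the (E)-methyl of the trisubstituted alkene; the vinyl group has no allylic hydrogen and the C4 centre is untouched.

Step 2
Reactants: 2 (2E,6R)-2,6-dimethylocta-2,7-diene-1,6-diol
Product: 4 (2R)-2-[(2S,5R)-5-ethenyl-5-methyloxolan-2-yl]propane-1,2-diol, via epoxy alcohol 3 (not isolated)
Conditions: Ti(OiPr)4 (cat.), D-(−)-diisopropyl tartrate, t-BuOOH, 4 Å MS, CH2Cl2, −20 °C; then camphorsulfonic acid (cat.), 0 °C → rt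
Reagents that add atoms: tert-butyl hydroperoxide, CC(C)(C)OO
Why: Sharpless epoxidation of the primary allylic alcohol (the tertiary allylic alcohol is inert) sets C10 and the epoxide face; the tertiary hydroxyl then opens the epoxide 5-exo at the carbon remote from the CH2OH group with inversion, which sets C1 (S) and the cis-oxolane.

Step 3
Reactants: 4 (2R)-2-[(2S,5R)-5-ethenyl-5-methyloxolan-2-yl]propane-1,2-diol
Product: 6 (2R,5S)-2-ethenyl-2-methyl-5-[(2R)-2-methyloxiran-2-yl]oxolane, via primary tosylate 5 (not isolated)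
Conditions: NaH, 1-(p-toluenesulfonyl)imidazole, THF, 0 °C → rt
Reagents that add atoms: none
Why: Selective sulfonylation of the primary hydroxyl and Williamson closure by the tertiary alkoxide give the terminal epoxide; the C10–O bond is not touched, so C10 keeps its configuration.

Step 4
Reactants: 6 (2R,5S)-2-ethenyl-2-methyl-5-[(2R)-2-methyloxiran-2-yl]oxolane
Product: 8 2-[(2R,5S)-2-methyl-5-[(2R)-2-methyloxiran-2-yl]oxolan-2-yl]ethan-1-ol, via alkylborane 7 (not isolated)
Conditions: 9-BBN, THF, 0 °C → rt; then NaOH aq, H2O2, 0 °C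
Reagents that add atoms: hydrogen peroxide, OO
Why: Anti-Markovnikov hydroboration–oxidation of the vinyl group on the quaternary carbon gives the C6 primary alcohol; the 2,2-disubstituted epoxide is inert to 9-BBN and to brief cold alkaline peroxide.

Step 5
Reactants: 8 2-[(2R,5S)-2-methyl-5-[(2R)-2-methyloxiran-2-yl]oxolan-2-yl]ethan-1-ol
Product: 9 (2R)-2-[(2S,5R)-5-(2-hydroxyethyl)-5-methyloxolan-2-yl]pent-4-en-2-ol
Conditions: vinylmagnesium bromide (excess), CuI (cat.), THF, −40 → 0 °C
Reagents that add atoms: vinylmagnesium bromide, C=C[Mg]Br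
Why: Copper-catalysed Grignard opening of the epoxide at its unsubstituted carbon forms C8–C9 and frees the tertiary C10 carbinol without touching the stereocentre.

Step 6
Reactants: 9 (2R)-2-[(2S,5R)-5-(2-hydroxyethyl)-5-methyloxolan-2-yl]pent-4-en-2-ol
Product: 10 bis(triethylsilyl) ether of 9 (O6 and O10 silylated)
Conditions: Et3SiOTf, 2,6-lutidine, CH2Cl2, −78 → 0 °C
Reagents that add atoms: triethylsilyl trifluoromethanesulfonate, CC[Si](CC)(CC)OS(=O)(=O)C(F)(F)F
Why: The silyl triflate silylates both the primary and the hindered tertiary hydroxyl in one operation; the two ethers differ enough in lability to be unmasked separately later.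

Step 7
Reactants: 10 bis(triethylsilyl) ether of 9
Product: 12 (3R)-3-[(2S,5R)-5-methyl-5-[2-(triethylsilyloxy)ethyl]oxolan-2-yl]-3-(triethylsilyloxy)butanal, via ozonide 11 (not isolated)
Conditions: O3, CH2Cl2, −78 °C; then PPh3, −78 °C → rt
Reagents that add atoms: ozone, [O-][O+]=O
Why: Ozonolysis of the only alkene with reductive work-up gives the C8 aldehyde; the β-oxygen is silylated, so retro-aldol cleavage is blocked.

Step 8
Reactants: 13 propiolic acid; 14 2-(trimethylsilyl)ethanol
Product: 15 2-(trimethylsilyl)ethyl propiolate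
Conditions: DCC, DMAP (cat.), CH2Cl2, −20 → 0 °C
Reagents that add atoms: none
Why: Steglich esterification at low temperature gives the fluoride-labile ester before the base-sensitive alkyne is used.

Step 9
Reactants: 15 2-(trimethylsilyl)ethyl propiolate; 12 (3R)-3-[(2S,5R)-5-methyl-5-[2-(triethylsilyloxy)ethyl]oxolan-2-yl]-3-(triethylsilyloxy)butanal
Product: 17 2-(trimethylsilyl)ethyl (4RS,6R)-4-hydroxy-6-[(2S,5R)-5-methyl-5-[2-(triethylsilyloxy)ethyl]oxolan-2-yl]-6-(triethylsilyloxy)hept-2-ynoate, via lithium acetylide 16 (not isolated)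
Conditions: LiN(SiMe3)2, THF, −78 °C; then 12, −78 °C
Reagents that add atoms: none
Why: 1,2-Addition of the lithium acetylide to the aldehyde forms C7–C8; the C8 configuration is not controlled here because it is erased in the next step.

Step 10
Reactants: 17 propargylic alcohol (C8 epimers)
Product: 18 2-(trimethylsilyl)ethyl (6R)-6-[(2S,5R)-5-methyl-5-[2-(triethylsilyloxy)ethyl]oxolan-2-yl]-4-oxo-6-(triethylsilyloxy)hept-2-ynoate
Conditions: Dess–Martin periodinane, NaHCO3, CH2Cl2, 0 °C → rt
Reagents that add atoms: none
Why: Buffered Dess–Martin oxidation converts both epimers into one ynone under neutral conditions that avoid β-elimination of the C10 silyloxy group.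

Step 11
Reactants: 18 ynone
Product: 19 2-(trimethylsilyl)ethyl (4S,6R)-4-hydroxy-6-[(2S,5R)-5-methyl-5-[2-(triethylsilyloxy)ethyl]oxolan-2-yl]-6-(triethylsilyloxy)hept-2-ynoate
Conditions: Ru[(S,S)-TsNCH(Ph)CH(Ph)NH](p-cymene) (cat., preformed amido complex), i-PrOH, rt
Reagents that add atoms: none
Why: Noyori asymmetric transfer hydrogenation of the alkynyl ketone under base-free conditions; the alkyne takes the place of the aryl group in the transition state, so the (S,S)-catalyst should give the (S)-carbinol at C8 by reagent control.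

Step 12
Reactants: 19 (4S)-propargylic alcohol
Product: 20 2-(trimethylsilyl)ethyl (4S,6R)-4-[(tert-butyldimethylsilyl)oxy]-6-[(2S,5R)-5-methyl-5-[2-(triethylsilyloxy)ethyl]oxolan-2-yl]-6-(triethylsilyloxy)hept-2-ynoate
Conditions: t-BuMe2SiOTf, 2,6-lutidine, CH2Cl2, −78 °C
Reagents that add atoms: tert-butyldimethylsilyl trifluoromethanesulfonate, CC(C)(C)[Si](C)(C)OS(=O)(=O)C(F)(F)F
Why: Silylation removes the only proton source that could quench the allenolate of the next step and gives the C8 ether that must outlast the primary ones.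

Step 13
Reactants: 20 C8-silylated ynoate
Product: 22 seco iodoenoate alcohol: (7Z)-7-iodo enoate with free C13 hydroxyl; C12 2-(trimethylsilyl)ethyl ester; 8-OTBS; 6-OTES; 10-OTES; (1S,4R,8S,10R), via magnesium iodoallenolate 21 (not isolated)
Conditions: MgI2, CH2Cl2, 0 °C; CH2O (monomer, cracked from paraformaldehyde), −20 → 0 °C
Reagents that add atoms: magnesium iodide, [Mg+2].[I-].[I-]; formaldehyde, C=O
Why: Iodo-aldol reaction (the β-iodo Morita–Baylis–Hillman manifold): iodide adds to C7 of the magnesium-activated ynoate and the allenolate is hydroxymethylated at C11; the small electrophile enters in the plane of the C7 substituents on the side away from iodine, as in the anti hydroiodination of alkynoates, so iodine ends cis to the ester.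

Step 14
Reactants: 22 seco iodoenoate alcohol
Product: 23 seco iodoenoate bis(tert-butyldimethylsilyl) ether: as 22 with 13-OTBS
Conditions: t-BuMe2SiCl, imidazole, DMF, 0 °C → rt
Reagents that add atoms: tert-butyldimethylsilyl chloride, CC(C)(C)[Si](C)(C)Cl
Why: Standard silylation of the primary allylic alcohol; as a silyl ether, unlike an ester, this allylic oxygen is not ionised by low-valent nickel.

Step 15
Reactants: 23 seco iodoenoate bis(tert-butyldimethylsilyl) ether
Product: 24 seco aldehyde: as 23 with C6 as the aldehyde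
Conditions: (COCl)2, DMSO, CH2Cl2, −78 → −30 °C; then Et3N, → 0 °C
Reagents that add atoms: none
Why: Under Swern conditions a primary triethylsilyl ether is cleaved and oxidised in one operation, whereas the tertiary triethylsilyl and the tert-butyldimethylsilyl ethers stay.

Step 16
Reactants: 24 seco aldehyde
Product: 25 seco acid: as 23 with C6 as the carboxylic acid
Conditions: NaClO2, NaH2PO4, 2-methyl-2-butene, t-BuOH/H2O, 0 °C → rt
Reagents that add atoms: sodium chlorite, [Na+].[O-]Cl=O
Why: Pinnick oxidation is selective for the aldehyde and leaves the iodoenoate, the silyl ethers and the silylethyl ester alone.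

Step 17
Reactants: 25 seco acid
Product: 26 seco thioester–vinyl iodide: C6 S-pyridin-2-yl thioester; (7Z)-7-iodo enoate; C12 2-(trimethylsilyl)ethyl ester; 8-OTBS; 13-OTBS; 10-OTES; (1S,4R,8S,10R)
Conditions: 2,2'-dipyridyl disulfide, PPh3, CH2Cl2, rt
Reagents that add atoms: 2,2'-dipyridyl disulfide, c1ccc(SSc2ccccn2)nc1
Why: Mukaiyama redox condensation (Corey–Nicolaou activation) gives the 2-pyridyl thioester under neutral conditions directly before its use.

Step 18
Reactants: 26 seco thioester–vinyl iodide
Product: 27 ten-membered (Z)-γ-keto enoate: C6 ketone cis to the C12 2-(trimethylsilyl)ethyl ester on C7=C11; 8-OTBS; 13-OTBS; 10-OTES; 1,4-ether bridge; (1S,4R,8S,10R)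
Conditions: NiBr2(dme) (30 mol%), 4,4'-di-tert-butyl-2,2'-bipyridine (35 mol%), Mn powder (4 equiv), N,N-dimethylacetamide, 25 °C, 26 added by syringe pump over 12 h (final 2 mM)
Reagents that add atoms: none
Why: Proposed new method: Mn reduces divalent nickel to zerovalent nickel, which adds oxidatively into the C7–I bond with retention of the (Z) geometry; one-electron reduction gives a monovalent vinylnickel that takes up the acyl–sulfur bond of the 2-pyridyl thioester, and the resulting trivalent acyl(vinyl)nickel forms C6–C7 by reductive elimination, with iodide and thiolate ending on manganese. The closest known reaction type is the intermolecular nickel-catalysed reductive ketone synthesis from organic halides and 2-pyridyl thioesters or acid chlorides; the intramolecular, ring-forming version on a tetrasubstituted iodoenoate is untested. The ten-membered ring is closed by C(sp2)–C(sp2) reductive elimination from a nickelacycle that holds C6 and C7, a union of two electrophilic carbons for which no ionic ring-closing mode exists. No stereocentre is formed; the one stereochemical demand is retention at C7=C11, which the configurational stability of the vinylnickel should secure, so that the C6 ketone stays cis to C12. Cross-coupling over dimerisation rests on the different activation of the two ends (oxidative addition at the iodide, thioester uptake only after reduction) and on slow addition at high dilution. The cis-oxolane turns the C5 and C9 arms to the same face and brings C6 within reach of C7. The silyl ethers and the silylethyl ester carry no bond that nickel or manganese should attack, which is why the allylic oxygens are not esters at this stage.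

Step 19
Reactants: 27 ten-membered (Z)-γ-keto enoate
Product: 30 ylidenebutenolide acetate: 12,6-lactone with C5=C6 (C4 and C7 cis); 13-OAc; 8-OTBS; 10-OTES, via hydroxybutenolide 28 (not isolated), via lactol acetate 29 (not isolated)
Conditions: Bu4NF, AcOH, THF, 0 °C; then Ac2O, Et3N, DMAP (cat.), 0 °C → rt; then DBU, 0 °C
Reagents that add atoms: acetic anhydride, CC(=O)OC(C)=O
Why: Buffered fluoride fragments the silylethyl ester and cleaves the unhindered primary silyl ether, while the hindered secondary C8 and tertiary C10 ethers should persist; the C12 carboxylate, held cis to the C6 ketone, closes to the hydroxybutenolide. Acetylation of the C13 hydroxyl and of the lactol hydroxyl, followed by base-induced loss of acetic acid across C5–C6, gives the enol lactone, whose geometry is fixed by the ring.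

Step 20
Reactants: 30 ylidenebutenolide acetate
Product: 31 diol: as 30 with free C8 and C10 hydroxyls
Conditions: HF·pyridine, pyridine, THF, 0 °C → rt
Reagents that add atoms: none
Why: Buffered HF removes the remaining secondary and tertiary silyl ethers without touching the acetate or the enol lactone; it is done before the epoxide is present.

Step 21
Reactants: 32 2-methylprop-2-en-1-ol
Product: 33 (R)-(2-methyloxiran-2-yl)methanol
Conditions: Ti(OiPr)4 (cat.), D-(−)-diisopropyl tartrate, cumene hydroperoxide, 4 Å MS, CH2Cl2, −20 °C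
Reagents that add atoms: cumene hydroperoxide, CC(C)(OO)c1ccccc1
Why: Sharpless epoxidation of the 1,1-disubstituted allylic alcohol; the D-tartrate delivers oxygen to the face that gives the (R)-epoxy alcohol.

Step 22
Reactants: 33 (R)-(2-methyloxiran-2-yl)methanol
Product: 34 (S)-2-methyloxirane-2-carboxylic acid
Conditions: RuCl3 hydrate (cat.), NaIO4, MeCN/EtOAc/H2O, 0 °C → rt
Reagents that add atoms: water, O
Why: RuO4 oxidation of the epoxy alcohol to the epoxy acid leaves the quaternary centre untouched; the descriptor changes from R to S only because the carboxyl group outranks the ring carbon.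

Step 23
Reactants: 34 (S)-2-methyloxirane-2-carboxylic acid; 31 diol
Product: 36 target: (1S,4R,8S,10R)-13-acetoxy-10-hydroxy-1,4-epoxygermacra-5,7(11)-dien-12,6-olide 8-[(2S)-2-methyloxirane-2-carboxylate], via mixed anhydride 35 (not isolated)
Conditions: 2,4,6-trichlorobenzoyl chloride, Et3N, THF, 0 °C → rt; then 31, DMAP, toluene, rt
Reagents that add atoms: none
Why: Yamaguchi esterification acylates the secondary allylic C8 hydroxyl; the tertiary C10 hydroxyl does not react, and the conditions are mild enough for the epoxide and the enol lactone.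

## Compound list

1 | (R)-linalool, (3R)-3,7-dimethylocta-1,6-dien-3-ol | C=C[C@](C)(O)CCC=C(C)C | starting material
2 | (2E,6R)-2,6-dimethylocta-2,7-diene-1,6-diol | C=C[C@](C)(O)CC/C=C(\C)CO | intermediate
3 | [(2R,3R)-3-[(3R)-3-hydroxy-3-methylpent-4-en-1-yl]-2-methyloxiran-2-yl]methanol | C=C[C@](C)(O)CC[C@H]1O[C@]1(C)CO | intermediate
4 | (2R)-2-[(2S,5R)-5-ethenyl-5-methyloxolan-2-yl]propane-1,2-diol | C=C[C@@]1(C)CC[C@H](O1)[C@](C)(O)CO | intermediate
5 | (2R)-2-[(2S,5R)-5-ethenyl-5-methyloxolan-2-yl]-2-hydroxypropyl 4-methylbenzenesulfonate | C=C[C@@]1(C)CC[C@H](O1)[C@](C)(O)COS(=O)(=O)c1ccc(C)cc1 | intermediate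
6 | (2R,5S)-2-ethenyl-2-methyl-5-[(2R)-2-methyloxiran-2-yl]oxolane | C=C[C@@]1(C)CC[C@H](O1)[C@@]1(C)CO1 | intermediate
7 | B-alkyl-9-borabicyclo[3.3.1]nonane adduct of 6 (boron on C6, stereocentres as in 6) | C1CC2CCCC(C1)B2CC[C@@]3(C)CC[C@H](O3)[C@@]3(C)CO3 | intermediate
8 | 2-[(2R,5S)-2-methyl-5-[(2R)-2-methyloxiran-2-yl]oxolan-2-yl]ethan-1-ol | OCC[C@@]1(C)CC[C@H](O1)[C@@]1(C)CO1 | intermediate
9 | (2R)-2-[(2S,5R)-5-(2-hydroxyethyl)-5-methyloxolan-2-yl]pent-4-en-2-ol | OCC[C@@]1(C)CC[C@H](O1)[C@](C)(O)CC=C | intermediate
10 | bis(triethylsilyl) ether of 9 | CC[Si](CC)(CC)OCC[C@@]1(C)CC[C@H](O1)[C@](C)(O[Si](CC)(CC)CC)CC=C | intermediate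
11 | ozonide (1,2,4-trioxolane) of 10 | CC[Si](CC)(CC)OCC[C@@]1(C)CC[C@H](O1)[C@](C)(O[Si](CC)(CC)CC)CC1OCOO1 | intermediate
12 | (3R)-3-[(2S,5R)-5-methyl-5-[2-(triethylsilyloxy)ethyl]oxolan-2-yl]-3-(triethylsilyloxy)butanal | CC[Si](CC)(CC)OCC[C@@]1(C)CC[C@H](O1)[C@](C)(O[Si](CC)(CC)CC)CC=O | intermediate
13 | propiolic acid | C#CC(=O)O | starting material
14 | 2-(trimethylsilyl)ethanol | C[Si](C)(C)CCO | starting material
15 | 2-(trimethylsilyl)ethyl propiolate | C#CC(=O)OCC[Si](C)(C)C | intermediate
16 | lithium acetylide of 15 | [Li]C#CC(=O)OCC[Si](C)(C)C | intermediate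
17 | 2-(trimethylsilyl)ethyl (4RS,6R)-4-hydroxy-6-[(2S,5R)-5-methyl-5-[2-(triethylsilyloxy)ethyl]oxolan-2-yl]-6-(triethylsilyloxy)hept-2-ynoate | CC[Si](CC)(CC)OCC[C@@]1(C)CC[C@H](O1)[C@](C)(O[Si](CC)(CC)CC)CC(O)C#CC(=O)OCC[Si](C)(C)C | intermediate
18 | 2-(trimethylsilyl)ethyl (6R)-6-[(2S,5R)-5-methyl-5-[2-(triethylsilyloxy)ethyl]oxolan-2-yl]-4-oxo-6-(triethylsilyloxy)hept-2-ynoate | CC[Si](CC)(CC)OCC[C@@]1(C)CC[C@H](O1)[C@](C)(O[Si](CC)(CC)CC)CC(=O)C#CC(=O)OCC[Si](C)(C)C | intermediate
19 | 2-(trimethylsilyl)ethyl (4S,6R)-4-hydroxy-6-[(2S,5R)-5-methyl-5-[2-(triethylsilyloxy)ethyl]oxolan-2-yl]-6-(triethylsilyloxy)hept-2-ynoate | CC[Si](CC)(CC)OCC[C@@]1(C)CC[C@H](O1)[C@](C)(O[Si](CC)(CC)CC)C[C@H](O)C#CC(=O)OCC[Si](C)(C)C | intermediate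
20 | 2-(trimethylsilyl)ethyl (4S,6R)-4-[(tert-butyldimethylsilyl)oxy]-6-[(2S,5R)-5-methyl-5-[2-(triethylsilyloxy)ethyl]oxolan-2-yl]-6-(triethylsilyloxy)hept-2-ynoate | CC[Si](CC)(CC)OCC[C@@]1(C)CC[C@H](O1)[C@](C)(O[Si](CC)(CC)CC)C[C@H](O[Si](C)(C)C(C)(C)C)C#CC(=O)OCC[Si](C)(C)C | intermediate
21 | magnesium iodoallenolate from 20 (iodine on C7, O–Mg ketene acetal at C12) | CC[Si](CC)(CC)OCC[C@@]1(C)CC[C@H](O1)[C@](C)(O[Si](CC)(CC)CC)C[C@H](O[Si](C)(C)C(C)(C)C)C(I)=C=C(O[Mg]I)OCC[Si](C)(C)C | intermediate
22 | 2-(trimethylsilyl)ethyl (2Z,4S,6R)-4-[(tert-butyldimethylsilyl)oxy]-2-(hydroxymethyl)-3-iodo-6-[(2S,5R)-5-methyl-5-[2-(triethylsilyloxy)ethyl]oxolan-2-yl]-6-(triethylsilyloxy)hept-2-enoate | CC[Si](CC)(CC)OCC[C@@]1(C)CC[C@H](O1)[C@](C)(O[Si](CC)(CC)CC)C[C@H](O[Si](C)(C)C(C)(C)C)/C(I)=C(\CO)C(=O)OCC[Si](C)(C)C | intermediate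
23 | 2-(trimethylsilyl)ethyl (2Z,4S,6R)-4-[(tert-butyldimethylsilyl)oxy]-2-{[(tert-butyldimethylsilyl)oxy]methyl}-3-iodo-6-[(2S,5R)-5-methyl-5-[2-(triethylsilyloxy)ethyl]oxolan-2-yl]-6-(triethylsilyloxy)hept-2-enoate | CC[Si](CC)(CC)OCC[C@@]1(C)CC[C@H](O1)[C@](C)(O[Si](CC)(CC)CC)C[C@H](O[Si](C)(C)C(C)(C)C)/C(I)=C(\CO[Si](C)(C)C(C)(C)C)C(=O)OCC[Si](C)(C)C | intermediate
24 | seco aldehyde: as 23 with the 5-(2-oxoethyl)oxolane arm (C6 aldehyde) | O=CC[C@@]1(C)CC[C@H](O1)[C@](C)(O[Si](CC)(CC)CC)C[C@H](O[Si](C)(C)C(C)(C)C)/C(I)=C(\CO[Si](C)(C)C(C)(C)C)C(=O)OCC[Si](C)(C)C | intermediate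
25 | seco acid: as 23 with the 5-(carboxymethyl)oxolane arm (C6 acid) | OC(=O)C[C@@]1(C)CC[C@H](O1)[C@](C)(O[Si](CC)(CC)CC)C[C@H](O[Si](C)(C)C(C)(C)C)/C(I)=C(\CO[Si](C)(C)C(C)(C)C)C(=O)OCC[Si](C)(C)C | intermediate
26 | seco thioester–vinyl iodide: C6 S-pyridin-2-yl thioester, (7Z)-7-iodo enoate, C12 2-(trimethylsilyl)ethyl ester, 8-OTBS, 13-OTBS, 10-OTES, (1S,4R,8S,10R) | O=C(Sc1ccccn1)C[C@@]1(C)CC[C@H](O1)[C@](C)(O[Si](CC)(CC)CC)C[C@H](O[Si](C)(C)C(C)(C)C)/C(I)=C(\CO[Si](C)(C)C(C)(C)C)C(=O)OCC[Si](C)(C)C | intermediate
27 | ten-membered (Z)-γ-keto enoate: C6 ketone cis to C12 2-(trimethylsilyl)ethyl ester, 8-OTBS, 13-OTBS, 10-OTES, (1S,4R,8S,10R) | O=C1C[C@@]2(C)CC[C@H](O2)[C@](C)(O[Si](CC)(CC)CC)C[C@H](O[Si](C)(C)C(C)(C)C)/C1=C(\CO[Si](C)(C)C(C)(C)C)C(=O)OCC[Si](C)(C)C | intermediate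
28 | hydroxybutenolide: 12,6-lactone with C6 hydroxyl (epimers), free C13 hydroxyl, 8-OTBS, 10-OTES | OCC1=C2C(O)(C[C@@]3(C)CC[C@H](O3)[C@](C)(O[Si](CC)(CC)CC)C[C@@H]2O[Si](C)(C)C(C)(C)C)OC1=O | intermediate
29 | lactol acetate: as 28 with acetates on O6 and O13 | CC(=O)OCC1=C2C(OC(C)=O)(C[C@@]3(C)CC[C@H](O3)[C@](C)(O[Si](CC)(CC)CC)C[C@@H]2O[Si](C)(C)C(C)(C)C)OC1=O | intermediate
30 | ylidenebutenolide acetate: 12,6-lactone, C5=C6 (C4 and C7 cis), 13-OAc, 8-OTBS, 10-OTES | CC(=O)OCC1=C2/C(=C\[C@@]3(C)CC[C@H](O3)[C@](C)(O[Si](CC)(CC)CC)C[C@@H]2O[Si](C)(C)C(C)(C)C)OC1=O | intermediate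
31 | diol: as 30 with free C8 (S) and C10 (R) hydroxyls | CC(=O)OCC1=C2/C(=C\[C@@]3(C)CC[C@H](O3)[C@](C)(O)C[C@@H]2O)OC1=O | intermediate
32 | 2-methylprop-2-en-1-ol | C=C(C)CO | starting material
33 | (R)-(2-methyloxiran-2-yl)methanol | OC[C@]1(C)CO1 | intermediate
34 | (S)-2-methyloxirane-2-carboxylic acid | OC(=O)[C@]1(C)CO1 | intermediate
35 | mixed anhydride of 34 with 2,4,6-trichlorobenzoic acid | O=C(OC(=O)[C@]1(C)CO1)c1c(Cl)cc(Cl)cc1Cl | intermediate
36 | CNP0142137.1: (1S,4R,8S,10R)-13-acetoxy-10-hydroxy-1,4-epoxygermacra-5,7(11)-dien-12,6-olide 8-[(2S)-2-methyloxirane-2-carboxylate] | CC(=O)OCC1=C2/C(=C\[C@@]3(C)CC[C@H](O3)[C@](C)(O)C[C@@H]2OC(=O)[C@]2(C)CO2)OC1=O | target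

## Step count and least certain steps

Total: 23 steps. Longest linear sequence: 20 steps from (R)-linalool (steps 1–7, 9–20 and 23). Steps 8, 21 and 22 prepare the two side fragments.

**Step 18 (key step, proposed new method).**
- What may go wrong: intermolecular coupling or homodimerisation of the vinyl iodide outrunning ring closure; protodehalogenation of the vinylnickel; loss of alkene geometry through the β-nickel enoate; decarbonylation of the acylnickel. All follow from the slow closure of a strained ten-membered ring at a tetrasubstituted carbon.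
- Fallback with known chemistry: it sets out from aldehyde 24 and comes back at hydroxybutenolide 28. An intramolecular Nozaki–Hiyama–Kishi reaction of 24 (CrCl2, NiCl2 cat., DMSO/THF, high dilution) forms C6–C7 as a carbinol, whose chromium alkoxide lactonises onto the cis ester to give the macrocyclic butenolide F1. Treatment with triisopropylsilyl triflate and Et3N gives the 2-silyloxyfuran F2. Oxidation with dimethyldioxirane gives the bis-silylated hydroxybutenolide F3, and buffered Bu4NF removes the primary silyl ether to reach 28. The second half of step 19 then follows as written.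

**Step 13 (iodo-aldol).**
- What may go wrong: insufficient facial selectivity in trapping the allenolate, which would give the (E)-iodoenoate; quenching of the allenolate by adventitious protons to the simple hydroiodination product; polymerisation of formaldehyde on the Lewis acid.
- Fallback: it sets out from ynoate 20 and comes back at 23. Pyrrolidine adds to 20 to give the β-enamino ester F4, which is hydrolysed under buffered conditions to the β-keto ester F5. Its lithium enolate, deprotonated between the carbonyls so that C8 is not touched, is hydroxymethylated with formaldehyde to F6 and silylated to F7. The chelated enolate of F7 is trapped with N-phenyltriflimide as the (Z)-enol triflate F8. Pd(PPh3)4, Me3SnSnMe3 and LiCl convert F8 with retention into the vinylstannane F9, and iodine replaces tin with retention to give 23.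

**Step 19 (selective fluoride cleavage and acylative dehydration).**
- What may go wrong: premature loss of the C8 or C10 silyl ether under fluoride, followed by acetylation at O8 or transannular capture of C6 by the C10 hydroxyl; incomplete elimination of the lactol acetate.
- Fallback: it sets out from 27 and comes back at 30, with the order of events changed. Buffered HF·pyridine removes only the primary C13 silyl ether to give the keto ester alcohol F10. Acetylation gives the acetate F11. Tris(dimethylamino)sulfonium difluorotrimethylsilicate in DMF then cleaves the silylethyl ester under nearly neutral conditions to the hydroxybutenolide acetate F12. Methanesulfonyl chloride and Et3N dehydrate F12 to 30 without an acylating agent.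

**Step 11 (transfer hydrogenation of the keto ynoate).**
- What may go wrong: conjugate addition of the alcohol solvent or over-reduction of the doubly activated alkyne, and erosion of selectivity by the remote quaternary centre.
- Fallback: it sets out from aldehyde 12 (with ester 15) and comes back at 19, bypassing 17 and 18. Ester 15 is added to 12 directly and enantioselectively with Me2Zn and the dinuclear zinc–ProPhenol catalyst. The ligand enantiomer that gives the (8S)-carbinol is chosen by Mosher analysis of the first adduct.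

## Further compounds

F1 | step 18 | macrocyclic butenolide: 12,6-lactone with C6–H (epimers), 8-OTBS, 13-OTBS, 10-OTES | CC(C)(C)[Si](C)(C)OCC1=C2C(C[C@@]3(C)CC[C@H](O3)[C@](C)(O[Si](CC)(CC)CC)C[C@@H]2O[Si](C)(C)C(C)(C)C)OC1=O
F2 | step 18 | 2-(triisopropylsilyloxy)furan from F1 (furan carbons C12, C11, C7, C6) | CC(C)(C)[Si](C)(C)OCC1=C(O[Si](C(C)C)(C(C)C)C(C)C)OC2=C1[C@@H](O[Si](C)(C)C(C)(C)C)C[C@@](C)(O[Si](CC)(CC)CC)[C@@H]1CC[C@@](C)(O1)C2
F3 | step 18 | bis-silylated hydroxybutenolide: as 28 with 13-OTBS | CC(C)(C)[Si](C)(C)OCC1=C2C(O)(C[C@@]3(C)CC[C@H](O3)[C@](C)(O[Si](CC)(CC)CC)C[C@@H]2O[Si](C)(C)C(C)(C)C)OC1=O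
F4 | step 13 | β-(pyrrolidin-1-yl) enoate from 20 (nitrogen on C7) | CC[Si](CC)(CC)OCC[C@@]1(C)CC[C@H](O1)[C@](C)(O[Si](CC)(CC)CC)C[C@H](O[Si](C)(C)C(C)(C)C)C(N1CCCC1)=CC(=O)OCC[Si](C)(C)C
F5 | step 13 | β-keto ester: C7 ketone, C11 methylene, 8-OTBS | CC[Si](CC)(CC)OCC[C@@]1(C)CC[C@H](O1)[C@](C)(O[Si](CC)(CC)CC)C[C@H](O[Si](C)(C)C(C)(C)C)C(=O)CC(=O)OCC[Si](C)(C)C
F6 | step 13 | α-(hydroxymethyl) β-keto ester (C11 epimers) | CC[Si](CC)(CC)OCC[C@@]1(C)CC[C@H](O1)[C@](C)(O[Si](CC)(CC)CC)C[C@H](O[Si](C)(C)C(C)(C)C)C(=O)C(CO)C(=O)OCC[Si](C)(C)C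
F7 | step 13 | α-{[(tert-butyldimethylsilyl)oxy]methyl} β-keto ester (C11 epimers) | CC[Si](CC)(CC)OCC[C@@]1(C)CC[C@H](O1)[C@](C)(O[Si](CC)(CC)CC)C[C@H](O[Si](C)(C)C(C)(C)C)C(=O)C(CO[Si](C)(C)C(C)(C)C)C(=O)OCC[Si](C)(C)C
F8 | step 13 | (Z)-enol triflate: as 23 with OSO2CF3 in place of iodine | CC[Si](CC)(CC)OCC[C@@]1(C)CC[C@H](O1)[C@](C)(O[Si](CC)(CC)CC)C[C@H](O[Si](C)(C)C(C)(C)C)/C(OS(=O)(=O)C(F)(F)F)=C(\CO[Si](C)(C)C(C)(C)C)C(=O)OCC[Si](C)(C)C
F9 | step 13 | (Z)-vinylstannane: as 23 with SnMe3 in place of iodine | CC[Si](CC)(CC)OCC[C@@]1(C)CC[C@H](O1)[C@](C)(O[Si](CC)(CC)CC)C[C@H](O[Si](C)(C)C(C)(C)C)/C([Sn](C)(C)C)=C(\CO[Si](C)(C)C(C)(C)C)C(=O)OCC[Si](C)(C)C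
F10 | step 19 | keto ester alcohol: as 27 with free C13 hydroxyl | O=C1C[C@@]2(C)CC[C@H](O2)[C@](C)(O[Si](CC)(CC)CC)C[C@H](O[Si](C)(C)C(C)(C)C)/C1=C(\CO)C(=O)OCC[Si](C)(C)C
F11 | step 19 | keto ester acetate: as 27 with 13-OAc | O=C1C[C@@]2(C)CC[C@H](O2)[C@](C)(O[Si](CC)(CC)CC)C[C@H](O[Si](C)(C)C(C)(C)C)/C1=C(\COC(C)=O)C(=O)OCC[Si](C)(C)C
F12 | step 19 | hydroxybutenolide acetate: as 28 with 13-OAc | CC(=O)OCC1=C2C(O)(C[C@@]3(C)CC[C@H](O3)[C@](C)(O[Si](CC)(CC)CC)C[C@@H]2O[Si](C)(C)C(C)(C)C)OC1=O
F0 | step 11 | none | none
A1 | alternative 1 | ethyl (2E)-3-{[(1S)-3-bromo-1-[(4R)-2,2,4-trimethyl-1,3-dioxolan-4-yl]propyl]oxy}but-2-enoate | CCOC(=O)/C=C(\C)O[C@@H](CCBr)[C@@]1(C)COC(C)(C)O1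
A2 | alternative 1 | ethyl 2-[(2R,5S)-2-methyl-5-[(4R)-2,2,4-trimethyl-1,3-dioxolan-4-yl]oxolan-2-yl]acetate | CCOC(=O)C[C@@]1(C)CC[C@H](O1)[C@@]2(C)COC(C)(C)O2
A3 | alternative 2 | (2R,3S,6E)-8-(benzyloxy)-1-[(tert-butyldimethylsilyl)oxy]-2,6-dimethyloct-6-ene-2,3-diol | c1ccccc1COC/C=C(\C)CC[C@H](O)[C@](C)(O)CO[Si](C)(C)C(C)(C)C
A4 | alternative 2 | (1R)-2-(benzyloxy)-1-{(2R,5S)-5-[(2R)-1-[(tert-butyldimethylsilyl)oxy]-2-hydroxypropan-2-yl]-2-methyloxolan-2-yl}ethan-1-ol | c1ccccc1COC[C@@H](O)[C@@]2(C)CC[C@H](O2)[C@](C)(O)CO[Si](C)(C)C(C)(C)C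
A5 | alternative 3 | eleven-membered cyclic sulfone: SO2 between C5 and C6 of the butenolide (C6–H), 8-OTBS, 13-OTBS, free 10-OH | CC(C)(C)[Si](C)(C)OCC1=C2C(S(=O)(=O)C[C@@]3(C)CC[C@H](O3)[C@](C)(O)C[C@@H]2O[Si](C)(C)C(C)(C)C)OC1=O
A6 | alternative 3 | bis-silyl ether of the macrocyclic ylidenebutenolide core: 8-OTBS, 13-OTBS, free 10-OH | CC(C)(C)[Si](C)(C)OCC1=C2/C(=C\[C@@]3(C)CC[C@H](O3)[C@](C)(O)C[C@@H]2O[Si](C)(C)C(C)(C)C)OC1=O
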